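**Plan**

- Cuts, numbering the chain from the alkyne carbon on the ring: the C9=C10 Z-alkene (Wittig), the chain C4(sp2)–C5(sp3) bond (key step), the C2–C3 enyne bond (Sonogashira), the alkyne carbon C1 (from a formyl group), the O–C ring bond of the oxolane (oxidative cyclisation) and the propargylic C–C bond to an epoxide.
- Forward: epoxide opening by lithium methyl propiolate, cobalt-catalysed aerobic cyclisation closing the single oxolane ring, hydrogenation, oxidation, Ohira–Bestmann alkynylation, Sonogashira to the (E)-iodoenyne, Ni-electrocatalytic decarboxylative alkenylation with a 6-chlorohexanoate redox-active ester, phosphonium salt, Z-selective Wittig with (E)-3-bromoacrolein.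
- Stereochemistry: the ester-bearing ring carbon comes from a commercial (S)-epoxide; the alkyne-bearing ring carbon is set trans to it by the oxidative cyclisation; the E-enyne comes from (E)-1,2-diiodoethene with retention, the Z-alkene from the non-stabilised ylide, the E-bromoalkene from a hydrozirconation-derived aldehyde.
- Enabling feature: chain C4 is the terminal sp2 carbon of the (E)-enyne C1≡C2–C3=C4 on the oxolane, a site for an alkyne-activated alkenyl iodide. Chain C5 is the first of four unbranched CH2 groups, so it can be a primary radical from a cheap ω-chloro acid.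
- The C9=C10–C11=C12 bromodiene would sit 5-exo to that radical, so it is carried as CH2Cl through the radical step and built afterwards.

Key step: step 8

Assumption: (S)-2-(but-3-en-1-yl)oxirane, (E)-1,2-diiodoethene, 6-chlorohexanoic acid and 3,3-diethoxyprop-1-yne are taken as purchasable.

**Step 1**
Reactants: 1 (S)-2-(but-3-en-1-yl)oxirane; 2 methyl propiolate
Product: 4 methyl (5S)-5-hydroxynon-8-en-2-ynoate, via lithium 3-methoxy-3-oxoprop-1-yn-1-ide 3 (not isolated)
Conditions: 2, n-BuLi, THF, −78 °C; BF3·OEt2, then 1, −78 °C; aq. NH4Cl quench at −78 °C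
Reagents that add atoms: none
Why: Yamaguchi–Hirao alkynylation, in which the BF3-activated terminal epoxide is opened by the acetylide at its unsubstituted carbon, so the stereocentre of 1 is not touched and becomes C5 of 4.

**Step 2**
Reactants: 4 methyl (5S)-5-hydroxynon-8-en-2-ynoate
Product: 5 methyl 4-[(2S,5S)-5-(hydroxymethyl)oxolan-2-yl]but-2-ynoate
Conditions: Co(modp)2 (10 mol %, divalent cobalt; modp = 1-morpholinocarbamoyl-4,4-dimethylpentane-1,3-dionate), t-BuOOH (cat.), O2 (1 atm), i-PrOH, 4 Å sieves, 55 °C
Reagents that add atoms: dioxygen, O=O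
Why: Mukaiyama aerobic oxidative cyclisation of the pent-4-en-1-ol unit, in which the cobalt-bound alkoxide adds 5-exo to the alkene with the carbinol substituent pseudo-equatorial, which should give the 2,5-trans oxolane, and the exocyclic radical is trapped by O2 and reduced to CH2OH while the electron-poor alkynoate stays a spectator.

**Step 3**
Reactants: 5 methyl 4-[(2S,5S)-5-(hydroxymethyl)oxolan-2-yl]but-2-ynoate
Product: 6 methyl 4-[(2R,5S)-5-(hydroxymethyl)oxolan-2-yl]butanoate
Conditions: H2 (1 atm), 10 % Pd/C, EtOAc, rt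
Reagents that add atoms: none
Why: Catalytic hydrogenation saturates the only π-system left; the ring C–O bond is separated from the alkyne by a CH2 and is not hydrogenolysed, and the change of descriptor at C2 is only a change of CIP priority.

**Step 4**
Reactants: 6 methyl 4-[(2R,5S)-5-(hydroxymethyl)oxolan-2-yl]butanoate
Product: 7 methyl 4-[(2R,5S)-5-formyloxolan-2-yl]butanoate
Conditions: TEMPO (10 mol %), PhI(OAc)2, CH2Cl2, rt; used crude
Reagents that add atoms: none
Why: Oxoammonium (TEMPO/PhI(OAc)2) oxidation of a primary alcohol stops at the aldehyde under non-basic conditions, so the α-alkoxy stereocentre should not epimerise.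

**Step 5**
Reactants: 7 methyl 4-[(2R,5S)-5-formyloxolan-2-yl]butanoate
Product: 8 methyl 4-[(2R,5S)-5-ethynyloxolan-2-yl]butanoate
Conditions: Ohira–Bestmann reagent, K2CO3, MeOH, 0 °C to rt
Reagents that add atoms: dimethyl (1-diazo-2-oxopropyl)phosphonate, COP(=O)(OC)C(=[N+]=[N-])C(C)=O
Why: Seyferth–Gilbert homologation in the Ohira–Bestmann form converts the aldehyde into the terminal alkyne under conditions mild enough to keep the α-alkoxy centre, and methanolysis of the methyl ester is degenerate.

**Step 6**
Reactants: 8 methyl 4-[(2R,5S)-5-ethynyloxolan-2-yl]butanoate; 9 (E)-1,2-diiodoethene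
Product: 10 methyl 4-[(2R,5S)-5-[(E)-4-iodobut-3-en-1-yn-1-yl]oxolan-2-yl]butanoate
Conditions: 9 (4 equiv), Pd(PPh3)4 (5 mol %, zerovalent palladium), CuI (10 mol %), Et3N, THF, rt, slow addition of 8
Reagents that add atoms: none
Why: Sonogashira coupling proceeds with retention of the alkene geometry, and the excess of the diiodide with slow addition of the alkyne should hold the reaction at mono-coupling.

**Step 7**
Reactants: 11 6-chlorohexanoic acid
Product: 12 1,3-dioxoisoindolin-2-yl 6-chlorohexanoate
Conditions: N-hydroxyphthalimide, N,N'-diisopropylcarbodiimide, DMAP (cat.), CH2Cl2, rt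
Reagents that add atoms: N-hydroxyphthalimide, O=C1c2ccccc2C(=O)N1O
Why: Steglich-type carbodiimide esterification gives the redox-active N-acyloxyphthalimide that serves as the radical precursor.

**Step 8**
Reactants: 10 methyl 4-[(2R,5S)-5-[(E)-4-iodobut-3-en-1-yn-1-yl]oxolan-2-yl]butanoate; 12 1,3-dioxoisoindolin-2-yl 6-chlorohexanoate
Product: 13 methyl 4-[(2R,5S)-5-[(E)-9-chloronon-3-en-1-yn-1-yl]oxolan-2-yl]butanoate
Conditions: 12 (2 equiv), NiCl2·6H2O (20 mol %), 2,2'-bipyridine (20 mol %), AgNO3 (0.3 equiv), LiCl, DMF, Mg anode/reticulated vitreous carbon cathode, undivided cell, constant current, rt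
Reagents that add atoms: none
Why: Cathodic reduction generates low-valent Ni(bpy), which inserts into the C(sp2)–I bond of 10 with retention of the E geometry, while the ester 12 accepts one electron (at the silver-coated cathode or from low-valent nickel), loses phthalimide anion and CO2 and releases the primary 5-chloropentyl radical; capture of this radical by the alkenylnickel species (divalent nickel) gives a trivalent alkyl(alkenyl)nickel that reductively eliminates the chain C4–C5 bond. The closest known reaction type is the Ni-electrocatalytic decarboxylative alkenylation of N-hydroxyphthalimide esters with alkenyl halides, a reductive cross-electrophile coupling run with a sacrificial Mg anode and a silver-nanoparticle-modified cathode. No ring is closed and no stereocentre is formed; the E geometry of C3=C4 is carried over from 9 by stereoretentive oxidative addition and reductive elimination, and the two oxolane stereocentres are remote spectators. The step needs cross-coupling over homo-coupling and reaction at C–I but not at C–Cl: the excess of the cheap ester 12 and the current-limited radical generation favour the cross product, and a primary alkyl chloride and a methyl ester are inert to Ni(bpy) at this potential. The radical has no alkene in a 5-exo position, because the C9=C10–C11=C12 bromodiene, which would turn it into a 5-hexenyl radical clock and offer nickel a second C(sp2)–halogen bond, is still masked as CH2Cl.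

**Step 9**
Reactants: 13 methyl 4-[(2R,5S)-5-[(E)-9-chloronon-3-en-1-yn-1-yl]oxolan-2-yl]butanoate
Product: 14 [(6E)-9-[(2S,5R)-5-(4-methoxy-4-oxobutyl)oxolan-2-yl]non-6-en-8-yn-1-yl]triphenylphosphonium iodide
Conditions: PPh3, NaI, MeCN, reflux
Reagents that add atoms: triphenylphosphine, c1ccc(cc1)P(c1ccccc1)c1ccccc1; sodium iodide, [Na+].[I-]
Why: In situ Finkelstein exchange followed by SN2 quaternisation of triphenylphosphine at the primary carbon gives the phosphonium iodide without touching the enyne or the ester.

**Step 10**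
Reactants: 15 3,3-diethoxyprop-1-yne
Product: 17 (E)-1-bromo-3,3-diethoxyprop-1-ene, via (E)-(3,3-diethoxyprop-1-en-1-yl)zirconocene chloride 16 (not isolated)
Conditions: Cp2Zr(H)Cl, CH2Cl2, rt; NBS, 0 °C
Reagents that add atoms: N-bromosuccinimide, BrN1C(=O)CCC1=O
Why: Hydrozirconation adds H and Zr syn with zirconium at the terminal carbon, and bromination of the C–Zr bond with retention should give the E-bromoalkene only.

**Step 11**
Reactants: 17 (E)-1-bromo-3,3-diethoxyprop-1-ene
Product: 18 (E)-3-bromoprop-2-enal
Conditions: 10 % aq. oxalic acid on SiO2, CH2Cl2, rt; dried solution used at once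
Reagents that add atoms: water, O
Why: Mild acid hydrolysis of the acetal unmasks the enal without isomerising the E-bromoalkene, and immediate use avoids loss of this volatile, labile aldehyde.

**Step 12**
Reactants: 14 [(6E)-9-[(2S,5R)-5-(4-methoxy-4-oxobutyl)oxolan-2-yl]non-6-en-8-yn-1-yl]triphenylphosphonium iodide; 18 (E)-3-bromoprop-2-enal
Product: 20 methyl 4-[(2R,5S)-5-[(3E,9Z,11E)-12-bromododeca-3,9,11-trien-1-yn-1-yl]oxolan-2-yl]butanoate, via phosphorus ylide 19 (not isolated)
Conditions: NaN(SiMe3)2 (1.0 equiv), THF, −78 to 0 °C; 18, −78 °C to rt, exclusion of light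
Reagents that add atoms: none
Why: Wittig olefination of a non-stabilised ylide under lithium-free conditions runs through the kinetically favoured cis-oxaphosphetane and should give the Z C9=C10 bond, while 1,2-addition to the enal leaves the E-bromoalkene intact.

**Compound list**

1 | (S)-2-(but-3-en-1-yl)oxirane | C=CCC[C@H]1CO1 | starting material
2 | methyl propiolate | COC(=O)C#C | starting material
3 | lithium 3-methoxy-3-oxoprop-1-yn-1-ide | [Li]C#CC(=O)OC | intermediate
4 | methyl (5S)-5-hydroxynon-8-en-2-ynoate | COC(=O)C#CC[C@@H](O)CCC=C | intermediate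
5 | methyl 4-[(2S,5S)-5-(hydroxymethyl)oxolan-2-yl]but-2-ynoate | COC(=O)C#CC[C@@H]1CC[C@@H](CO)O1 | intermediate
6 | methyl 4-[(2R,5S)-5-(hydroxymethyl)oxolan-2-yl]butanoate | COC(=O)CCC[C@@H]1CC[C@@H](CO)O1 | intermediate
7 | methyl 4-[(2R,5S)-5-formyloxolan-2-yl]butanoate | COC(=O)CCC[C@@H]1CC[C@@H](C=O)O1 | intermediate
8 | methyl 4-[(2R,5S)-5-ethynyloxolan-2-yl]butanoate | COC(=O)CCC[C@@H]1CC[C@@H](C#C)O1 | intermediate
9 | (E)-1,2-diiodoethene | I/C=C/I | starting material
10 | methyl 4-[(2R,5S)-5-[(E)-4-iodobut-3-en-1-yn-1-yl]oxolan-2-yl]butanoate | COC(=O)CCC[C@@H]1CC[C@@H](C#C/C=C/I)O1 | intermediate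
11 | 6-chlorohexanoic acid | OC(=O)CCCCCCl | starting material
12 | 1,3-dioxoisoindolin-2-yl 6-chlorohexanoate | O=C(CCCCCCl)ON1C(=O)c2ccccc2C1=O | intermediate
13 | methyl 4-[(2R,5S)-5-[(E)-9-chloronon-3-en-1-yn-1-yl]oxolan-2-yl]butanoate | COC(=O)CCC[C@@H]1CC[C@@H](C#C/C=C/CCCCCCl)O1 | intermediate
14 | [(6E)-9-[(2S,5R)-5-(4-methoxy-4-oxobutyl)oxolan-2-yl]non-6-en-8-yn-1-yl]triphenylphosphonium iodide | COC(=O)CCC[C@@H]1CC[C@@H](C#C/C=C/CCCCC[P+](c2ccccc2)(c2ccccc2)c2ccccc2)O1.[I-] | intermediate
15 | 3,3-diethoxyprop-1-yne | CCOC(OCC)C#C | starting material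
16 | (E)-(3,3-diethoxyprop-1-en-1-yl)zirconocene chloride | CCOC(OCC)/C=C/[Zr](Cl)(C1C=CC=C1)C1C=CC=C1 | intermediate
17 | (E)-1-bromo-3,3-diethoxyprop-1-ene | CCOC(OCC)/C=C/Br | intermediate
18 | (E)-3-bromoprop-2-enal | O=C/C=C/Br | intermediate
19 | methyl 4-[(2R,5S)-5-[(3E)-9-(triphenyl-λ5-phosphanylidene)non-3-en-1-yn-1-yl]oxolan-2-yl]butanoate | COC(=O)CCC[C@@H]1CC[C@@H](C#C/C=C/CCCCC=P(c2ccccc2)(c2ccccc2)c2ccccc2)O1 | intermediate
20 | methyl 4-[(2R,5S)-5-[(3E,9Z,11E)-12-bromododeca-3,9,11-trien-1-yn-1-yl]oxolan-2-yl]butanoate | COC(=O)CCC[C@@H]1CC[C@@H](C#C/C=C/CCCC/C=C\C=C\Br)O1 | target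

**Totals**

Total step count: 12. Longest linear sequence: 9 steps (steps 1 to 6, 8, 9 and 12).

**Steps most likely to fail**

Step 8. Reductive homo-coupling or protodeiodination of the alkenyl iodide may outrun capture of the alkyl radical, and the alkenylnickel intermediate may lose part of its E geometry. The fallback sets out from 10 and comes back at 13 by a two-electron route. Hydroboration of 5-chloropent-1-ene (C=CCCCCl) with 9-borabicyclo[3.3.1]nonane in THF should give 9-(5-chloropentyl)-9-borabicyclo[3.3.1]nonane F1. A Suzuki–Miyaura B-alkyl coupling of F1 with 10 (PdCl2(dppf), AsPh3, Cs2CO3, DMF/THF/H2O, rt) should then give 13 with retention of the E geometry.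

Step 2. The conjugated alkynoate may be consumed by peroxyl radicals or cobalt hydride species under the aerobic conditions, and the trans selectivity may be incomplete. The fallback sets out from 4 and comes back at 5 by stereospecific epoxide opening.
- Epoxidation of 4 with mCPBA (CH2Cl2, NaHCO3, 0 °C) should give methyl (5S)-5-hydroxy-7-(oxiran-2-yl)hept-2-ynoate F2 as both oxirane epimers.
- Hydrolytic kinetic resolution with (R,R)-(salen)Co(OAc) (trivalent cobalt; salen = N,N'-bis(3,5-di-tert-butylsalicylidene)cyclohexane-1,2-diamine dianion) and 0.55 equiv of water should leave methyl (5S)-5-hydroxy-7-[(2R)-oxiran-2-yl]hept-2-ynoate F3. This is the catalyst enantiomer expected to leave (R)-alkyloxiranes unreacted. The other epimer should be hydrolysed to methyl (5S,8S)-5,8,9-trihydroxynon-2-ynoate F4.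
- Camphorsulfonic acid in CH2Cl2 should then close F3 by 5-exo attack of the C5 hydroxyl with inversion at the oxirane carbon, which gives the trans oxolane 5.

Step 12. The β-bromo enal may decompose or lose HBr under the basic conditions, and Z selectivity may erode. The fallback sets out from 14 (through ylide 19) and comes back at 20.
- Wittig reaction of 19 with commercial 3-(trimethylsilyl)prop-2-ynal (NaN(SiMe3)2, THF, −78 °C) should give methyl 4-[(2R,5S)-5-[(3E,9Z)-12-(trimethylsilyl)dodeca-3,9-diene-1,11-diyn-1-yl]oxolan-2-yl]butanoate F5.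
- K2CO3 in MeOH should give methyl 4-[(2R,5S)-5-[(3E,9Z)-dodeca-3,9-diene-1,11-diyn-1-yl]oxolan-2-yl]butanoate F6.
- Hydrozirconation of the terminal alkyne with Cp2Zr(H)Cl (1.1 equiv, CH2Cl2, rt) should give methyl 4-[(2R,5S)-5-[(3E,9Z,11E)-12-[chlorobis(cyclopentadienyl)zirconio]dodeca-3,9,11-trien-1-yn-1-yl]oxolan-2-yl]butanoate F7, which NBS at 0 °C should convert into 20 with retention.

**Further compounds**

F1 | step 8 | 9-(5-chloropentyl)-9-borabicyclo[3.3.1]nonane | ClCCCCCB1C2CCCC1CCC2
F2 | step 2 | methyl (5S)-5-hydroxy-7-(oxiran-2-yl)hept-2-ynoate (both oxirane epimers) | COC(=O)C#CC[C@@H](O)CCC1CO1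
F3 | step 2 | methyl (5S)-5-hydroxy-7-[(2R)-oxiran-2-yl]hept-2-ynoate | COC(=O)C#CC[C@@H](O)CC[C@@H]1CO1
F4 | step 2 | methyl (5S,8S)-5,8,9-trihydroxynon-2-ynoate | COC(=O)C#CC[C@@H](O)CC[C@H](O)CO
F5 | step 12 | methyl 4-[(2R,5S)-5-[(3E,9Z)-12-(trimethylsilyl)dodeca-3,9-diene-1,11-diyn-1-yl]oxolan-2-yl]butanoate | COC(=O)CCC[C@@H]1CC[C@@H](C#C/C=C/CCCC/C=C\C#C[Si](C)(C)C)O1
F6 | step 12 | methyl 4-[(2R,5S)-5-[(3E,9Z)-dodeca-3,9-diene-1,11-diyn-1-yl]oxolan-2-yl]butanoate | COC(=O)CCC[C@@H]1CC[C@@H](C#C/C=C/CCCC/C=C\C#C)O1
F7 | step 12 | methyl 4-[(2R,5S)-5-[(3E,9Z,11E)-12-[chlorobis(cyclopentadienyl)zirconio]dodeca-3,9,11-trien-1-yn-1-yl]oxolan-2-yl]butanoate | COC(=O)CCC[C@@H]1CC[C@@H](C#C/C=C/CCCC/C=C\C=C\[Zr](Cl)(C2C=CC=C2)C2C=CC=C2)O1
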